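Locants used throughout: the indane carbons are C1 (bears ring A), C2 (bears ring C), C3 (bears Cα), C3a and C7a; ring B is the indane benzo ring. The dihydrobenzofuran is O1′, C2′ (ring E), C3′ (ring D), C3a′, C4′ (bonded to C2), C6′ and C7a′; ring C is its benzo ring and ring F is the aryl group on Cα. The systematic names in the compound list number the indane from the other end.

## Analysis of the target

Target 28 is a resveratrol-type trimer on an indane core. The cyclopentane ring (C1, C2, C3, C3a, C7a) is fused to the resorcinol ring B and carries ring A on C1, a 2,3-dihydrobenzofuran (rings C, D, E) on C2 through C4′, and the carbinol Cα(OH)–ring F on C3. It has six stereocentres: C1 (S), C2 (R) and C3 (S) are contiguous and all-trans, Cα (S) lies outside the ring next to C3, and C2′ (R) and C3′ (R) are trans on the dihydrofuran. The flat ring C separates the indane cluster from the C2′/C3′ pair, so neither can control the other and each needs its own source of absolute configuration. The sensitive groups are the eight phenols, the 4-hydroxybenzylic alcohol at Cα (it ionises to a quinone methide) and the benzylic aryl ether C2′–O1′ (acid opens it to a cation stabilised by ring E). A cation at C1 must also be avoided, because ring D can reach it and close a seven-membered ring. The difficulty is that every ring is an electron-rich nucleophile, ring B is flanked on both sides at C7a, and three adjacent ring carbons each carry a large substituent. The strategy rests on one feature: C3 is a benzylic carbon of ring B that carries the one-carbon unit Cα, and C2, a benzylic carbon of ring C, is the fifth atom from it along C3–C3a–C7a–C1–C2. A carbene at C3 is therefore placed for a 1,5 C–H insertion that forms C2–C3 and closes the five-membered ring.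

## Retrosynthetic reasoning

**28 to 27.** The Cα–H bond is cut last. The 4-hydroxybenzylic alcohol is the most fragile group, so Cα stays a ketone (27) until the final step. The reduction must set Cα as S under control of the adjacent C3.

**27 to 26.** The eight O–CH3 bonds are cut. Methyl ethers are the only phenol protection that survives Lewis acids, organolithium, carbene and cross-coupling chemistry. They are removed at the ketone stage, where Cα cannot ionise.

**26 to 24 and 25, and 24 to 23.** The Cα–ring F bond is cut. The ester carbon of 23 is Cα itself, already at the acyl oxidation level. An N-methoxy-N-methylamide (24) lets the arylmagnesium reagent 25 add once only.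

**23 to 21 (through 22).** The C2–C3 bond is cut. This is the only disconnection that opens the cyclopentane without producing a cation at C1 or C2, which ring D or ring B would trap. It gives an aryldiazoacetate (21) that is one diazo transfer from a plain arylacetate. The forward step must insert the C3 carbene into one C2–H bond, place ring C trans to ring A, and leave an epimerisable C3 that base can settle to all-trans.

**21 to 20 to 19.** The diazo group comes off to give arylacetate 20. The C1–H and C2–H bonds are then traced back to the triarylethylene 19. C1 is a diarylmethine with no heteroatom and cannot be made through a cation, so asymmetric hydrogenation of a geometrically pure alkene is the way to set it.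

**19 to 17 and 18, and 17 to 13 and 16.** The two aryl–alkene bonds at C1 are cut. A carbonyl olefination at C1 was rejected: a diaryl ketone with two ortho substituents beside an enolisable arylacetate would react poorly and without control of geometry. The 1,1-dibromoalkene 13 takes up the bulky ring B boronate 16 at the bromine trans to ring C, then the small boronic acid 18 at the remaining one. This fixes the alkene geometry by the order of the couplings.

**16 to 15 to 14.** The C–B and C–Br bonds on ring B are cut. Commercial 14 brominates at the position ortho to the acetate arm and para to a methoxy group, exactly where C1 must attach.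

**13 to 12 to 10 (through 11).** The C1=C2 bond and then the C4′–C2 bond are cut. C2 enters as a formyl carbon on the aryllithium 11, made from the bromide 10. C4′ is meta to both ring C oxygens and cannot be functionalised late, so the bromine is carried from the start.

**10 to 9 to 7 (through 8), and 7 to 6.** The C2′–C3′ bond is cut; it is formed by the same kind of 1,5 carbene insertion used for the indane, here from a diaryldiazomethane (8) into the O–CH2 group. The insertion fixes C3′ by catalyst control but gives the cis ring (9). C2′ is benzylic to ring E and is corrected by acid equilibration to trans (10). Both dihydrobenzofuran stereocentres are thus set on a small compound, long before the indane.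

**6 to 4 and 5, and 4 to 1 and 2 (through 3).** The O–CH2 ether bond and the C3′–C3a′ bond are cut. Acylation of 1 by 2 places the ring D ketone ortho to bromine. The same Lewis acid then removes only the methyl ether chelated to the new carbonyl, which frees the future O1′ for benzylation by 5.

## Alternatives that were turned down

**Alternative 1:** The disconnection cuts the two neighbouring carbon substituents of ring C, C4′–C2 and C3a′–C3′, by inserting an aryne into the C–C bond of a β-ketoester. In the forward step fluoride releases the aryne from silyl triflate A2. The enolate carbon of β-ketoester A3 (the later C2) adds at the aryne carbon meta to methoxy (C4′), the aryl anion at C3a′ closes onto the ketone, and the four-membered alkoxide fragments to the ortho-aroyl arylacetate A1.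
- For it: a single convergent step with regiochemistry dictated by the methoxy group puts C2 and the C3′ carbonyl with ring D on ring C. On this point it is stronger than the chosen route, which needs steps 1 and 6 for the same two carbons.
- Against it: the step closes no ring and sets no stereocentre. C2 in A1 is an acidic CH2 next to an ester, so the indane would have to be closed by enolate chemistry with C1, C2 and C3 all still uncontrolled. The O1′ oxygen is still a methyl ether, and A2 takes several steps to make.
- Comparison: it solves fragment assembly only. The chosen key step closes the carbocycle and sets two of its three stereocentres, and step 1 gives the bromo analogue of A1 in one operation from commercial materials.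

**Alternative 2:** The disconnection cuts C3a–C4 and builds ring B last. In the forward step aqueous hydroxide opens the 2-methyl-4-pyranone of A5, which is fused to the fully substituted cyclopentane. In the opened form the terminal methyl carbon (C4) adds to the ring carbonyl (C3a), and dehydration with enolisation gives the 5,7-dihydroxyindane A4.
- For it: the ring closure is an aldol condensation driven by aromatisation, with no competing C–H or arene sites. On chemoselectivity of ring closure it is stronger than a carbene insertion. Ring B also appears with free phenols.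
- Against it: the key step makes one bond and no stereocentre, and A5 with its three contiguous stereocentres needs a separate, longer sequence. Hot hydroxide meets a silyloxy group β to the C3a carbonyl, so elimination and C3 epimerisation threaten. A4 has Cα at the alcohol level while six methyl ethers remain, and the later Lewis-acid demethylation would ionise Cα.
- Comparison: the chosen route forms the ring and two stereocentres in the key step on a commercial ring B, and keeps Cα as a carbonyl through the demethylation.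

**Alternative 3:** The disconnection cuts C2′–C3′ and O1′–C2′, so that the dihydrofuran is made last on the finished indane. In the forward step base eliminates sulfinate from the ortho-hydroxybenzhydryl sulfone A7 to give an ortho-quinone methide of ring C. The sulfonium ylide A8 adds at C3′ and the phenoxide displaces the sulfide at C2′, giving A6 (identical with 26).
- For it: it forms two bonds, one ring and two stereocentres, which is more bond formation than the chosen key step and equal in rings and stereocentres. Trans selectivity is inherent, and the indane would be made without a dihydrobenzofuran present to interfere.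
- Against it: the quinone methide is planar, and the only element that could choose its face is the indane substituent at C4′. The sense of that bias is unpredictable and it may work against a chiral ylide. A failure costs the most advanced material.
- Comparison: the chosen route sets C3′ by catalyst control and C2′ by equilibration on a 24-carbon fragment. It accepts in exchange that the indane closure must tolerate the dihydrobenzofuran.

Key step: step 14

Remark: the absolute sense of induction of Rh2(R-PTAD)4 (step 4) and of [Ir(cod)((S)-tBu-PHOX)]BArF (step 12) is assigned by analogy with simpler substrates; the antipodal complex is used if the opposite sense is met, with no other change.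

## Route

Step 1
Reactants: 1 1-bromo-3,5-dimethoxybenzene; 2 3,5-dimethoxybenzoyl chloride
Product: 4 (2-bromo-6-hydroxy-4-methoxyphenyl)(3,5-dimethoxyphenyl)methanone, via tetramethoxy ketone 3 (not isolated)
Conditions: AlCl3 (2.5 equiv), CH2Cl2, 0 °C to 40 °C; aq. HCl
Reagents that add atoms: none
Why: Friedel–Crafts acylation: the acylium ion from 2 attacks 1 para to one methoxy group and ortho to bromine, the two equivalent such positions outweighing the one between the methoxy groups. AlCl3 chelated between the new carbonyl and the neighbouring OMe then cleaves only that methyl ether (ortho-selective demethylation), freeing the oxygen that becomes O1′.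

Step 2
Reactants: 4 (2-bromo-6-hydroxy-4-methoxyphenyl)(3,5-dimethoxyphenyl)methanone; 5 4-methoxybenzyl chloride
Product: 6 {2-bromo-4-methoxy-6-[(4-methoxyphenyl)methoxy]phenyl}(3,5-dimethoxyphenyl)methanone
Conditions: K2CO3, DMF, 60 °C
Reagents that add atoms: none
Why: Williamson etherification of the acidic ortho-acylphenol; the 4-methoxybenzyl group is not a protecting group here but brings in C2′ and ring E.

Step 3
Reactants: 6 {2-bromo-4-methoxy-6-[(4-methoxyphenyl)methoxy]phenyl}(3,5-dimethoxyphenyl)methanone
Product: 7 hydrazone of 6, (2-bromo-4-methoxy-6-[(4-methoxyphenyl)methoxy]phenyl)(3,5-dimethoxyphenyl)methanone hydrazone (E/Z mixture)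
Conditions: N2H4·H2O (excess), AcOH (cat.), EtOH, 80 °C
Reagents that add atoms: hydrazine hydrate, NN.O
Why: Condensation of hydrazine with the diaryl ketone gives the N-unsubstituted hydrazone, the precursor of the diaryldiazomethane; the carbonyl has two ortho substituents and reacts slowly, hence excess reagent, acid catalysis and heat.

Step 4
Reactants: 7 hydrazone of 6
Product: 9 (2S,3R)-4-bromo-3-(3,5-dimethoxyphenyl)-6-methoxy-2-(4-methoxyphenyl)-2,3-dihydro-1-benzofuran (2,3-cis), via diaryldiazomethane 8 (not isolated)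
Conditions: MnO2, CH2Cl2, 0 °C, filter; Rh2(R-PTAD)4 (1 mol %), CH2Cl2, 0 °C
Reagents that add atoms: none
Why: MnO2 dehydrogenates the hydrazone to 8, and Rh2(R-PTAD)4 converts it to a donor/donor carbene that inserts into the adjacent O–CH2 bond (enantioselective intramolecular 1,5 C–H insertion of diaryl carbenes to 2,3-diaryl-2,3-dihydrobenzofurans). The chiral carboxylate ligands set C3′ as R and the compact three-centre transition state should give mainly the 2,3-cis isomer; C2′ is corrected in step 5.

Step 5
Reactants: 9 (2S,3R)-4-bromo-3-(3,5-dimethoxyphenyl)-6-methoxy-2-(4-methoxyphenyl)-2,3-dihydro-1-benzofuran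
Product: 10 (2R,3R)-4-bromo-3-(3,5-dimethoxyphenyl)-6-methoxy-2-(4-methoxyphenyl)-2,3-dihydro-1-benzofuran (2,3-trans)
Conditions: TFA, CH2Cl2, 0 °C to rt
Reagents that add atoms: none
Why: Acid-mediated epimerisation of a 2-aryl-2,3-dihydrobenzofuran: TFA reversibly ionises the benzylic C2′–O1′ bond (cation stabilised by ring E) and the phenol recloses to the more stable trans ring. C3′ is not involved, so its configuration from step 4 now fixes C2′ as R.

Step 6
Reactants: 10 (2R,3R)-4-bromo-3-(3,5-dimethoxyphenyl)-6-methoxy-2-(4-methoxyphenyl)-2,3-dihydro-1-benzofuran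
Product: 12 (2R,3R)-3-(3,5-dimethoxyphenyl)-6-methoxy-2-(4-methoxyphenyl)-2,3-dihydro-1-benzofuran-4-carbaldehyde, via aryllithium 11 (not isolated)
Conditions: n-BuLi, THF, −78 °C; DMF, −78 to 0 °C; aq. NH4Cl
Reagents that add atoms: N,N-dimethylformamide, CN(C)C=O
Why: Bromine–lithium exchange at −78 °C is faster than any deprotonation, and formylation of the aryllithium gives the aldehyde whose carbon is the future C2.

Step 7
Reactants: 12 (2R,3R)-3-(3,5-dimethoxyphenyl)-6-methoxy-2-(4-methoxyphenyl)-2,3-dihydro-1-benzofuran-4-carbaldehyde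
Product: 13 (2R,3R)-4-(2,2-dibromoethenyl)-3-(3,5-dimethoxyphenyl)-6-methoxy-2-(4-methoxyphenyl)-2,3-dihydro-1-benzofuran
Conditions: CBr4, PPh3, CH2Cl2, 0 °C
Reagents that add atoms: carbon tetrabromide, BrC(Br)(Br)Br
Why: Ramirez (Corey–Fuchs) dibromoolefination with Ph3P=CBr2 made in the flask; the new carbon is C1, and its two C–Br bonds differ in hindrance, so they can take up ring B and ring A one after the other.

Step 8
Reactants: 14 methyl 2-(3,5-dimethoxyphenyl)acetate
Product: 15 methyl 2-(2-bromo-3,5-dimethoxyphenyl)acetate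
Conditions: NBS, MeCN, 0 °C to rt
Reagents that add atoms: N-bromosuccinimide, O=C1CCC(=O)N1Br
Why: Electrophilic aromatic bromination; the position ortho to the acetate arm and para to a methoxy group is more reactive and less hindered than the one between the two methoxy groups.

Step 9
Reactants: 15 methyl 2-(2-bromo-3,5-dimethoxyphenyl)acetate
Product: 16 methyl 2-[3,5-dimethoxy-2-(4,4,5,5-tetramethyl-1,3,2-dioxaborolan-2-yl)phenyl]acetate
Conditions: B2pin2, Pd(dppf)Cl2 (5 mol %), KOAc, 1,4-dioxane, 90 °C
Reagents that add atoms: bis(pinacolato)diboron, CC1(C)OB(OC1(C)C)B1OC(C)(C)C(C)(C)O1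
Why: Miyaura borylation; KOAc is too weak a base to enolise the arylacetate, and the pinacol ester can be purified.

Step 10
Reactants: 13 (2R,3R)-4-(2,2-dibromoethenyl)-3-(3,5-dimethoxyphenyl)-6-methoxy-2-(4-methoxyphenyl)-2,3-dihydro-1-benzofuran; 16 methyl 2-[3,5-dimethoxy-2-(4,4,5,5-tetramethyl-1,3,2-dioxaborolan-2-yl)phenyl]acetate
Product: 17 methyl 2-[2-[(Z)-1-bromo-2-[(2R,3R)-3-(3,5-dimethoxyphenyl)-6-methoxy-2-(4-methoxyphenyl)-2,3-dihydro-1-benzofuran-4-yl]ethenyl]-3,5-dimethoxyphenyl]acetate
Conditions: Pd2(dba)3 (2.5 mol %), tris(2-furyl)phosphine (15 mol %), K3PO4, 1,4-dioxane/H2O, 65 °C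
Reagents that add atoms: none
Why: Suzuki coupling of a 1,1-dibromoalkene is selective for the C–Br bond trans to the aryl substituent, the less hindered one for oxidative addition. The bulky ring B therefore enters trans to ring C and the remaining bromine is cis to ring C; the weakly donating phosphine leaves the second C–Br bond untouched at this temperature.

Step 11
Reactants: 17 methyl 2-[2-[(Z)-1-bromo-2-[(2R,3R)-3-(3,5-dimethoxyphenyl)-6-methoxy-2-(4-methoxyphenyl)-2,3-dihydro-1-benzofuran-4-yl]ethenyl]-3,5-dimethoxyphenyl]acetate; 18 4-methoxyphenylboronic acid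
Product: 19 methyl 2-[2-[(E)-2-[(2R,3R)-3-(3,5-dimethoxyphenyl)-6-methoxy-2-(4-methoxyphenyl)-2,3-dihydro-1-benzofuran-4-yl]-1-(4-methoxyphenyl)ethenyl]-3,5-dimethoxyphenyl]acetate
Conditions: Pd(OAc)2 (5 mol %), SPhos (10 mol %), K3PO4, toluene/H2O, 90 °C
Reagents that add atoms: none
Why: Second Suzuki coupling with retention of alkene geometry; the small, electron-rich boronic acid and the SPhos ligand compensate for the hindered alkenyl bromide. The alkene is a single geometric isomer (ring B trans to ring C), which step 12 requires.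

Step 12
Reactants: 19 methyl 2-[2-[(E)-2-[(2R,3R)-3-(3,5-dimethoxyphenyl)-6-methoxy-2-(4-methoxyphenyl)-2,3-dihydro-1-benzofuran-4-yl]-1-(4-methoxyphenyl)ethenyl]-3,5-dimethoxyphenyl]acetate
Product: 20 methyl 2-[2-[(1S)-2-[(2R,3R)-3-(3,5-dimethoxyphenyl)-6-methoxy-2-(4-methoxyphenyl)-2,3-dihydro-1-benzofuran-4-yl]-1-(4-methoxyphenyl)ethyl]-3,5-dimethoxyphenyl]acetate
Conditions: H2 (50 bar), [Ir(cod)((S)-tBu-PHOX)]BArF (2 mol %), CH2Cl2, rt
Reagents that add atoms: none
Why: Asymmetric hydrogenation of an unfunctionalised trisubstituted 1,1-diarylalkene with a cationic iridium N,P complex: the catalyst reads the position of the single vinylic hydrogen, not the difference between the two aryl groups, so a geometrically pure alkene gives one configuration at the diarylmethine carbon. Hydrogen is delivered to the face that makes C1 S; the remote C2′ and C3′ have no influence.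

Step 13
Reactants: 20 methyl 2-[2-[(1S)-2-[(2R,3R)-3-(3,5-dimethoxyphenyl)-6-methoxy-2-(4-methoxyphenyl)-2,3-dihydro-1-benzofuran-4-yl]-1-(4-methoxyphenyl)ethyl]-3,5-dimethoxyphenyl]acetate
Product: 21 methyl 2-diazo-2-[2-[(1S)-2-[(2R,3R)-3-(3,5-dimethoxyphenyl)-6-methoxy-2-(4-methoxyphenyl)-2,3-dihydro-1-benzofuran-4-yl]-1-(4-methoxyphenyl)ethyl]-3,5-dimethoxyphenyl]acetate
Conditions: p-ABSA, DBU, MeCN, 0 °C to rt
Reagents that add atoms: 4-acetamidobenzenesulfonyl azide (p-ABSA), CC(=O)Nc1ccc(cc1)S(=O)(=O)N=[N+]=[N-]
Why: Regitz diazo transfer to an arylacetate; the only C–H bonds acidic enough for DBU are those of the CH2CO2Me group.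

Step 14
Reactants: 21 methyl 2-diazo-2-[2-[(1S)-2-[(2R,3R)-3-(3,5-dimethoxyphenyl)-6-methoxy-2-(4-methoxyphenyl)-2,3-dihydro-1-benzofuran-4-yl]-1-(4-methoxyphenyl)ethyl]-3,5-dimethoxyphenyl]acetate
Product: 23 methyl (1S,2R,3S)-2-[(2R,3R)-3-(3,5-dimethoxyphenyl)-6-methoxy-2-(4-methoxyphenyl)-2,3-dihydro-1-benzofuran-4-yl]-4,6-dimethoxy-3-(4-methoxyphenyl)-2,3-dihydro-1H-indene-1-carboxylate (all-trans), via 2,3-cis ester 22 (not isolated)
Conditions: Rh2(S-PTTL)4 (2 mol %), toluene, −40 to 0 °C, slow addition of 21; then DBU, 60 °C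
Reagents that add atoms: none
Why: Rh2(S-PTTL)4 expels N2 from 21 to give an electrophilic donor/acceptor carbene at C3. The carbene carbon takes up the C2–H bond on the fifth atom (C3–C3a–C7a–C1–C2) through a three-centre, hydride-transfer-like transition state with retention at carbon, forming C2–C3; the closest known reaction is the Rh2(O2CR)4-catalysed intramolecular 1,5 C–H insertion of ortho-alkyl aryldiazoacetates to indane-1-carboxylates and of their ether analogues to dihydrobenzofurans. The one ring closed is the cyclopentane of the indane, by 1,5 insertion through a six-centre array of C3, C3a, C7a, C1, C2 and H. C2 is set as R by the existing C1 stereocentre: of the two diastereotopic C2 hydrogens the one is used that leaves ring C trans to ring A in the envelope transition state, and the phthalimide wall of the (S)-ligand is chosen to reinforce this. C3 is formed kinetically mainly cis to ring C (22) and is then set as S under thermodynamic control, because DBU enolises the benzylic ester and the all-trans ester is the most stable isomer. The step needs site selectivity for the C2 methylene over the doubly benzylic C1–H, over the arene positions of rings A and C and over carbene dimerisation; the five-membered ring size, the tempered electrophilicity of a donor/acceptor carbene, the bulky ligand sphere, low temperature and slow addition secure it. C1, C2′ and C3′ are not touched.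

Step 15
Reactants: 23 methyl (1S,2R,3S)-2-[(2R,3R)-3-(3,5-dimethoxyphenyl)-6-methoxy-2-(4-methoxyphenyl)-2,3-dihydro-1-benzofuran-4-yl]-4,6-dimethoxy-3-(4-methoxyphenyl)-2,3-dihydro-1H-indene-1-carboxylate
Product: 24 (1S,2R,3S)-2-[(2R,3R)-3-(3,5-dimethoxyphenyl)-6-methoxy-2-(4-methoxyphenyl)-2,3-dihydro-1-benzofuran-4-yl]-N,4,6-trimethoxy-3-(4-methoxyphenyl)-N-methyl-2,3-dihydro-1H-indene-1-carboxamide
Conditions: MeNH(OMe)·HCl, i-PrMgCl, THF, −20 to 0 °C
Reagents that add atoms: N,O-dimethylhydroxylamine hydrochloride, CNOC.Cl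
Why: Direct aminolysis of the methyl ester by the chloromagnesium amide made in the flask (Weinreb amide formation); any reversible enolisation at C3 returns the thermodynamically preferred trans arrangement.

Step 16
Reactants: 24 (1S,2R,3S)-2-[(2R,3R)-3-(3,5-dimethoxyphenyl)-6-methoxy-2-(4-methoxyphenyl)-2,3-dihydro-1-benzofuran-4-yl]-N,4,6-trimethoxy-3-(4-methoxyphenyl)-N-methyl-2,3-dihydro-1H-indene-1-carboxamide; 25 4-methoxyphenylmagnesium bromide
Product: 26 [(1S,2R,3S)-2-[(2R,3R)-3-(3,5-dimethoxyphenyl)-6-methoxy-2-(4-methoxyphenyl)-2,3-dihydro-1-benzofuran-4-yl]-4,6-dimethoxy-3-(4-methoxyphenyl)-2,3-dihydro-1H-inden-1-yl](4-methoxyphenyl)methanone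
Conditions: THF, 0 °C to rt; aq. NH4Cl
Reagents that add atoms: none
Why: Grignard addition to a Weinreb amide stops at the ketone because the five-membered magnesium chelate survives until work-up; the former ester carbon becomes Cα with ring F attached.

Step 17
Reactants: 26 [(1S,2R,3S)-2-[(2R,3R)-3-(3,5-dimethoxyphenyl)-6-methoxy-2-(4-methoxyphenyl)-2,3-dihydro-1-benzofuran-4-yl]-4,6-dimethoxy-3-(4-methoxyphenyl)-2,3-dihydro-1H-inden-1-yl](4-methoxyphenyl)methanone
Product: 27 [(1S,2R,3S)-2-[(2R,3R)-3-(3,5-dihydroxyphenyl)-6-hydroxy-2-(4-hydroxyphenyl)-2,3-dihydro-1-benzofuran-4-yl]-4,6-dihydroxy-3-(4-hydroxyphenyl)-2,3-dihydro-1H-inden-1-yl](4-hydroxyphenyl)methanone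
Conditions: BBr3 (excess), CH2Cl2, −78 °C to rt; MeOH, H2O
Reagents that add atoms: none
Why: BBr3 cleaves all eight aryl methyl ethers; it is used while Cα is still a ketone, which cannot ionise. If the benzylic C2′–O1′ bond opens reversibly it recloses to the trans ring already present, and the trans C2/C3 relation keeps the activated ketone out of reach of ring C.

Step 18
Reactants: 27 [(1S,2R,3S)-2-[(2R,3R)-3-(3,5-dihydroxyphenyl)-6-hydroxy-2-(4-hydroxyphenyl)-2,3-dihydro-1-benzofuran-4-yl]-4,6-dihydroxy-3-(4-hydroxyphenyl)-2,3-dihydro-1H-inden-1-yl](4-hydroxyphenyl)methanone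
Product: 28 (1S,2R,3S)-2-[(2R,3R)-3-(3,5-dihydroxyphenyl)-6-hydroxy-2-(4-hydroxyphenyl)-2,3-dihydro-1-benzofuran-4-yl]-1-[(S)-hydroxy(4-hydroxyphenyl)methyl]-3-(4-hydroxyphenyl)-2,3-dihydro-1H-indene-4,6-diol (target)
Conditions: NaBH4, MeOH/THF, −20 to 0 °C; pH 7 buffer
Reagents that add atoms: none
Why: Hydride addition to the aryl ketone under Felkin–Anh control by C3: with the aryl carbon C3a as the large group anti to the incoming hydride and C3–H on the side of ring F, attack gives the (S)-carbinol. Near-neutral work-up keeps the 4-hydroxybenzylic alcohol from ionising.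

## Compound list

1 | 1-bromo-3,5-dimethoxybenzene | COc1cc(Br)cc(OC)c1 | starting material
2 | 3,5-dimethoxybenzoyl chloride | COc1cc(cc(OC)c1)C(Cl)=O | starting material
3 | (2-bromo-4,6-dimethoxyphenyl)(3,5-dimethoxyphenyl)methanone | COc1cc(Br)c(C(=O)c2cc(OC)cc(OC)c2)c(OC)c1 | intermediate (not isolated)
4 | (2-bromo-6-hydroxy-4-methoxyphenyl)(3,5-dimethoxyphenyl)methanone | COc1cc(O)c(C(=O)c2cc(OC)cc(OC)c2)c(Br)c1 | intermediate
5 | 4-methoxybenzyl chloride | COc1ccc(CCl)cc1 | starting material
6 | {2-bromo-4-methoxy-6-[(4-methoxyphenyl)methoxy]phenyl}(3,5-dimethoxyphenyl)methanone | COc1ccc(COc2cc(OC)cc(Br)c2C(=O)c2cc(OC)cc(OC)c2)cc1 | intermediate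
7 | hydrazone of 6 (E/Z mixture) | COc1ccc(COc2cc(OC)cc(Br)c2C(=NN)c2cc(OC)cc(OC)c2)cc1 | intermediate
8 | 1-bromo-2-[diazo(3,5-dimethoxyphenyl)methyl]-5-methoxy-3-[(4-methoxyphenyl)methoxy]benzene | COc1ccc(COc2cc(OC)cc(Br)c2C(=[N+]=[N-])c2cc(OC)cc(OC)c2)cc1 | intermediate (not isolated)
9 | (2S,3R)-4-bromo-3-(3,5-dimethoxyphenyl)-6-methoxy-2-(4-methoxyphenyl)-2,3-dihydro-1-benzofuran (cis) | Brc1cc(OC)cc2c1[C@@H](c1cc(OC)cc(OC)c1)[C@@H](c1ccc(OC)cc1)O2 | intermediate
10 | (2R,3R)-4-bromo-3-(3,5-dimethoxyphenyl)-6-methoxy-2-(4-methoxyphenyl)-2,3-dihydro-1-benzofuran (trans) | Brc1cc(OC)cc2c1[C@@H](c1cc(OC)cc(OC)c1)[C@H](c1ccc(OC)cc1)O2 | intermediate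
11 | [(2R,3R)-3-(3,5-dimethoxyphenyl)-6-methoxy-2-(4-methoxyphenyl)-2,3-dihydro-1-benzofuran-4-yl]lithium | [Li]c1cc(OC)cc2c1[C@@H](c1cc(OC)cc(OC)c1)[C@H](c1ccc(OC)cc1)O2 | intermediate (not isolated)
12 | (2R,3R)-3-(3,5-dimethoxyphenyl)-6-methoxy-2-(4-methoxyphenyl)-2,3-dihydro-1-benzofuran-4-carbaldehyde | O=Cc1cc(OC)cc2c1[C@@H](c1cc(OC)cc(OC)c1)[C@H](c1ccc(OC)cc1)O2 | intermediate
13 | (2R,3R)-4-(2,2-dibromoethenyl)-3-(3,5-dimethoxyphenyl)-6-methoxy-2-(4-methoxyphenyl)-2,3-dihydro-1-benzofuran | BrC(Br)=Cc1cc(OC)cc2c1[C@@H](c1cc(OC)cc(OC)c1)[C@H](c1ccc(OC)cc1)O2 | intermediate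
14 | methyl 2-(3,5-dimethoxyphenyl)acetate | COC(=O)Cc1cc(OC)cc(OC)c1 | starting material
15 | methyl 2-(2-bromo-3,5-dimethoxyphenyl)acetate | COC(=O)Cc1cc(OC)cc(OC)c1Br | intermediate
16 | methyl 2-[3,5-dimethoxy-2-(4,4,5,5-tetramethyl-1,3,2-dioxaborolan-2-yl)phenyl]acetate | COC(=O)Cc1cc(OC)cc(OC)c1B1OC(C)(C)C(C)(C)O1 | intermediate
17 | methyl 2-[2-[(Z)-1-bromo-2-[(2R,3R)-3-(3,5-dimethoxyphenyl)-6-methoxy-2-(4-methoxyphenyl)-2,3-dihydro-1-benzofuran-4-yl]ethenyl]-3,5-dimethoxyphenyl]acetate | COC(=O)Cc1cc(OC)cc(OC)c1/C(Br)=C/c1cc(OC)cc2c1[C@@H](c1cc(OC)cc(OC)c1)[C@H](c1ccc(OC)cc1)O2 | intermediate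
18 | 4-methoxyphenylboronic acid | COc1ccc(B(O)O)cc1 | starting material
19 | methyl 2-[2-[(E)-2-[(2R,3R)-3-(3,5-dimethoxyphenyl)-6-methoxy-2-(4-methoxyphenyl)-2,3-dihydro-1-benzofuran-4-yl]-1-(4-methoxyphenyl)ethenyl]-3,5-dimethoxyphenyl]acetate | COC(=O)Cc1cc(OC)cc(OC)c1/C(c1ccc(OC)cc1)=C/c1cc(OC)cc2c1[C@@H](c1cc(OC)cc(OC)c1)[C@H](c1ccc(OC)cc1)O2 | intermediate
20 | methyl 2-[2-[(1S)-2-[(2R,3R)-3-(3,5-dimethoxyphenyl)-6-methoxy-2-(4-methoxyphenyl)-2,3-dihydro-1-benzofuran-4-yl]-1-(4-methoxyphenyl)ethyl]-3,5-dimethoxyphenyl]acetate | COC(=O)Cc1cc(OC)cc(OC)c1[C@H](c1ccc(OC)cc1)Cc1cc(OC)cc2c1[C@@H](c1cc(OC)cc(OC)c1)[C@H](c1ccc(OC)cc1)O2 | intermediate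
21 | methyl 2-diazo-2-[2-[(1S)-2-[(2R,3R)-3-(3,5-dimethoxyphenyl)-6-methoxy-2-(4-methoxyphenyl)-2,3-dihydro-1-benzofuran-4-yl]-1-(4-methoxyphenyl)ethyl]-3,5-dimethoxyphenyl]acetate | COC(=O)C(=[N+]=[N-])c1cc(OC)cc(OC)c1[C@H](c1ccc(OC)cc1)Cc1cc(OC)cc2c1[C@@H](c1cc(OC)cc(OC)c1)[C@H](c1ccc(OC)cc1)O2 | intermediate
22 | methyl (1R,2R,3S)-2-[(2R,3R)-3-(3,5-dimethoxyphenyl)-6-methoxy-2-(4-methoxyphenyl)-2,3-dihydro-1-benzofuran-4-yl]-4,6-dimethoxy-3-(4-methoxyphenyl)-2,3-dihydro-1H-indene-1-carboxylate (ester cis to ring C) | COc1ccc([C@H]2c3c(OC)cc(OC)cc3[C@H](C(=O)OC)[C@@H]2c2cc(OC)cc3c2[C@@H](c2cc(OC)cc(OC)c2)[C@H](c2ccc(OC)cc2)O3)cc1 | intermediate (not isolated)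
23 | methyl (1S,2R,3S)-2-[(2R,3R)-3-(3,5-dimethoxyphenyl)-6-methoxy-2-(4-methoxyphenyl)-2,3-dihydro-1-benzofuran-4-yl]-4,6-dimethoxy-3-(4-methoxyphenyl)-2,3-dihydro-1H-indene-1-carboxylate (all-trans) | COc1ccc([C@H]2c3c(OC)cc(OC)cc3[C@@H](C(=O)OC)[C@@H]2c2cc(OC)cc3c2[C@@H](c2cc(OC)cc(OC)c2)[C@H](c2ccc(OC)cc2)O3)cc1 | intermediate
24 | (1S,2R,3S)-2-[(2R,3R)-3-(3,5-dimethoxyphenyl)-6-methoxy-2-(4-methoxyphenyl)-2,3-dihydro-1-benzofuran-4-yl]-N,4,6-trimethoxy-3-(4-methoxyphenyl)-N-methyl-2,3-dihydro-1H-indene-1-carboxamide | COc1ccc([C@H]2c3c(OC)cc(OC)cc3[C@@H](C(=O)N(C)OC)[C@@H]2c2cc(OC)cc3c2[C@@H](c2cc(OC)cc(OC)c2)[C@H](c2ccc(OC)cc2)O3)cc1 | intermediate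
25 | 4-methoxyphenylmagnesium bromide | COc1ccc([Mg]Br)cc1 | starting material
26 | [(1S,2R,3S)-2-[(2R,3R)-3-(3,5-dimethoxyphenyl)-6-methoxy-2-(4-methoxyphenyl)-2,3-dihydro-1-benzofuran-4-yl]-4,6-dimethoxy-3-(4-methoxyphenyl)-2,3-dihydro-1H-inden-1-yl](4-methoxyphenyl)methanone | COc1ccc([C@H]2c3c(OC)cc(OC)cc3[C@@H](C(=O)c3ccc(OC)cc3)[C@@H]2c2cc(OC)cc3c2[C@@H](c2cc(OC)cc(OC)c2)[C@H](c2ccc(OC)cc2)O3)cc1 | intermediate
27 | [(1S,2R,3S)-2-[(2R,3R)-3-(3,5-dihydroxyphenyl)-6-hydroxy-2-(4-hydroxyphenyl)-2,3-dihydro-1-benzofuran-4-yl]-4,6-dihydroxy-3-(4-hydroxyphenyl)-2,3-dihydro-1H-inden-1-yl](4-hydroxyphenyl)methanone | Oc1ccc([C@H]2c3c(O)cc(O)cc3[C@@H](C(=O)c3ccc(O)cc3)[C@@H]2c2cc(O)cc3c2[C@@H](c2cc(O)cc(O)c2)[C@H](c2ccc(O)cc2)O3)cc1 | intermediate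
28 | (1S,2R,3S)-2-[(2R,3R)-3-(3,5-dihydroxyphenyl)-6-hydroxy-2-(4-hydroxyphenyl)-2,3-dihydro-1-benzofuran-4-yl]-1-[(S)-hydroxy(4-hydroxyphenyl)methyl]-3-(4-hydroxyphenyl)-2,3-dihydro-1H-indene-4,6-diol | Oc1ccc([C@H]2c3c(O)cc(O)cc3[C@@H]([C@H](O)c3ccc(O)cc3)[C@@H]2c2cc(O)cc3c2[C@@H](c2cc(O)cc(O)c2)[C@H](c2ccc(O)cc2)O3)cc1 | target

## Step count and least certain steps

Total step count: 18. Longest linear sequence: 16 steps (steps 1–7 and 10–18); the ring B branch (steps 8 and 9) joins at step 10.

**Step 14 (key step).** Most likely to go wrong: hydride transfer from the doubly benzylic, very electron-rich C1–H to the carbene instead of the C2–H, which would return an alkene and no ring. Also possible are electrophilic attack of the carbene on the activated C5′ position of ring C or on ring A, and the wrong choice between the two C2 hydrogens (ring C cis to ring A) if the ligand opposes the substrate preference. Fallback: from 21, decompose the diazo ester with Co(TPP) (cobalt tetraphenylporphyrin, divalent cobalt) in place of Rh2(S-PTTL)4. This changes the mechanism to a stepwise radical one. The cobalt-bound carbene radical abstracts a hydrogen atom through the six-membered 1,5 transition state that radicals strongly prefer, which reaches C2–H and not C1–H. The C2 radical then closes onto C3, and DBU equilibration as before returns the route to 23. No new isolated compound is involved.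

**Step 12.** Most likely to go wrong: very slow hydrogenation, because the alkene carries an aryl group with two ortho substituents and a second ortho-substituted aryl group. The acidic iridium hydride may also trigger protonation of the triarylethylene and cyclisation through a C1 cation, and face selection may be poor. Fallback: from 19, saponify with LiOH to the acid (E)-2-[2-[2-[(2R,3R)-dihydrobenzofuran-4-yl]-1-(4-methoxyphenyl)ethenyl]-3,5-dimethoxyphenyl]acetic acid F1. Hydrogenate F1 under carboxylate direction with [Ir(cod)(SIPHOX)]BArF (spiro axis and oxazoline of like configuration; the enantiomer that makes C1 S), H2 and Et3N in MeOH, where the bound carboxylate delivers the metal to the hindered alkene, to give the (1S)-acid F2. Re-esterify with trimethylsilyldiazomethane to return at 20.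

**Step 4.** Most likely to go wrong: incomplete hydrazone formation upstream (step 3) at the doubly ortho-substituted ketone, azine formation during oxidation, and reduced enantioselectivity of the insertion because of the ortho bromine. Fallback: from 4, reduce the ketone with NaBH4 to the benzhydrol 3-bromo-2-[hydroxy(3,5-dimethoxyphenyl)methyl]-5-methoxyphenol F3. Convert F3 with 4-methylbenzenesulfinic acid to the sulfone 3-bromo-2-[(3,5-dimethoxyphenyl)(4-methylbenzenesulfonyl)methyl]-5-methoxyphenol F4. Treat F4 with Cs2CO3 and the S-(4-methoxybenzyl)sulfonium salt of a chiral sulfide (isothiocineole): elimination gives the ortho-quinone methide, the ylide adds at C3′ and the phenoxide closes at C2′, giving the trans ring directly. This returns at 10 and bypasses steps 2–5.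

**Step 10.** Most likely to go wrong: protodeboronation of the hindered, electron-rich boronate 16 before transmetalation, and erosion of mono-selectivity if forcing conditions are needed. Fallback (reversed polarity, with the hindered partner as the electrophile): from 13, bromine–lithium exchange with n-BuLi at −110 °C and trapping with B2pin2 gives, after 1,2-boryl migration, the 1,1-diborylalkene (2R,3R)-4-[2,2-bis(pinacolboryl)ethenyl]dihydrobenzofuran F5. Suzuki coupling of F5 with bromide 15 (Pd(OAc)2, SPhos, K3PO4) at the less hindered boryl group trans to ring C gives the (E)-alkenylboronate F6. A second coupling of F6 with 4-iodoanisole returns at 19.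

**Step 17.** Most likely to go wrong: Lewis-acid opening of the benzylic C2′–O1′ bond followed by bromide capture or rearrangement instead of reclosure, and incomplete cleavage of the eight ethers. Fallback: from 26, nucleophilic demethylation with NaSEt in DMF at 130–150 °C. This is SN2 attack at the methyl groups under basic conditions, where no benzylic cation can form, and it returns at 27. No new isolated compound is involved.

**Step 18.** Most likely to go wrong: poor facial selectivity if the C2 substituent rather than the C3a aryl carbon acts as the large group, sluggish reduction of the phenoxide-deactivated ketone, and ionisation of the product carbinol on work-up. Fallback (reagent control on a protected substrate): from 27, silylate all eight phenols with TBSCl and imidazole to the octa-TBS ketone F7. Reduce F7 with BH3·SMe2 and the 2-methyl-CBS-oxazaborolidine enantiomer that gives the (S)-carbinol F8 (aryl group as the large substituent). Remove the silyl groups with TBAF buffered with AcOH at 0 °C to return at 28.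

## Further compounds

F0 | step 14 | none | none
F1 | step 12 | 2-[2-[(E)-2-[(2R,3R)-3-(3,5-dimethoxyphenyl)-6-methoxy-2-(4-methoxyphenyl)-2,3-dihydro-1-benzofuran-4-yl]-1-(4-methoxyphenyl)ethenyl]-3,5-dimethoxyphenyl]acetic acid | OC(=O)Cc1cc(OC)cc(OC)c1/C(c1ccc(OC)cc1)=C/c1cc(OC)cc2c1[C@@H](c1cc(OC)cc(OC)c1)[C@H](c1ccc(OC)cc1)O2
F2 | step 12 | 2-[2-[(1S)-2-[(2R,3R)-3-(3,5-dimethoxyphenyl)-6-methoxy-2-(4-methoxyphenyl)-2,3-dihydro-1-benzofuran-4-yl]-1-(4-methoxyphenyl)ethyl]-3,5-dimethoxyphenyl]acetic acid | OC(=O)Cc1cc(OC)cc(OC)c1[C@H](c1ccc(OC)cc1)Cc1cc(OC)cc2c1[C@@H](c1cc(OC)cc(OC)c1)[C@H](c1ccc(OC)cc1)O2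
F3 | step 4 | 3-bromo-2-[hydroxy(3,5-dimethoxyphenyl)methyl]-5-methoxyphenol (racemic) | COc1cc(O)c(C(O)c2cc(OC)cc(OC)c2)c(Br)c1
F4 | step 4 | 3-bromo-2-[(3,5-dimethoxyphenyl)(4-methylbenzenesulfonyl)methyl]-5-methoxyphenol (racemic) | COc1cc(O)c(C(c2cc(OC)cc(OC)c2)S(=O)(=O)c2ccc(C)cc2)c(Br)c1
F5 | step 10 | (2R,3R)-4-[2,2-bis(4,4,5,5-tetramethyl-1,3,2-dioxaborolan-2-yl)ethenyl]-3-(3,5-dimethoxyphenyl)-6-methoxy-2-(4-methoxyphenyl)-2,3-dihydro-1-benzofuran | CC1(C)OB(OC1(C)C)C(B1OC(C)(C)C(C)(C)O1)=Cc1cc(OC)cc2c1[C@@H](c1cc(OC)cc(OC)c1)[C@H](c1ccc(OC)cc1)O2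
F6 | step 10 | methyl 2-[2-[(E)-2-[(2R,3R)-3-(3,5-dimethoxyphenyl)-6-methoxy-2-(4-methoxyphenyl)-2,3-dihydro-1-benzofuran-4-yl]-1-(4,4,5,5-tetramethyl-1,3,2-dioxaborolan-2-yl)ethenyl]-3,5-dimethoxyphenyl]acetate | COC(=O)Cc1cc(OC)cc(OC)c1/C(B1OC(C)(C)C(C)(C)O1)=C/c1cc(OC)cc2c1[C@@H](c1cc(OC)cc(OC)c1)[C@H](c1ccc(OC)cc1)O2
F0 | step 17 | none | none
F7 | step 18 | octakis(tert-butyldimethylsilyl) ether of ketone 27 | CC(C)(C)[Si](C)(C)Oc1ccc([C@H]2c3c(O[Si](C)(C)C(C)(C)C)cc(O[Si](C)(C)C(C)(C)C)cc3[C@@H](C(=O)c3ccc(O[Si](C)(C)C(C)(C)C)cc3)[C@@H]2c2cc(O[Si](C)(C)C(C)(C)C)cc3c2[C@@H](c2cc(O[Si](C)(C)C(C)(C)C)cc(O[Si](C)(C)C(C)(C)C)c2)[C@H](c2ccc(O[Si](C)(C)C(C)(C)C)cc2)O3)cc1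
F8 | step 18 | octakis(tert-butyldimethylsilyl) ether of target 28, (S)-carbinol | CC(C)(C)[Si](C)(C)Oc1ccc([C@H]2c3c(O[Si](C)(C)C(C)(C)C)cc(O[Si](C)(C)C(C)(C)C)cc3[C@@H]([C@H](O)c3ccc(O[Si](C)(C)C(C)(C)C)cc3)[C@@H]2c2cc(O[Si](C)(C)C(C)(C)C)cc3c2[C@@H](c2cc(O[Si](C)(C)C(C)(C)C)cc(O[Si](C)(C)C(C)(C)C)c2)[C@H](c2ccc(O[Si](C)(C)C(C)(C)C)cc2)O3)cc1
A1 | alternative 1 | methyl 2-[2-(3,5-dimethoxybenzoyl)-3,5-dimethoxyphenyl]acetate | COC(=O)Cc1cc(OC)cc(OC)c1C(=O)c1cc(OC)cc(OC)c1
A2 | alternative 1 | 3,5-dimethoxy-2-(trimethylsilyl)phenyl trifluoromethanesulfonate | COc1cc(OC)c([Si](C)(C)C)c(OS(=O)(=O)C(F)(F)F)c1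
A3 | alternative 1 | methyl 3-(3,5-dimethoxyphenyl)-3-oxopropanoate | COC(=O)CC(=O)c1cc(OC)cc(OC)c1
A4 | alternative 2 | all-trans 5,7-dihydroxyindane with Cα as tert-butyldimethylsilyl ether and the other six phenols as methyl ethers | COc1ccc([C@H]2c3c(O)cc(O)cc3[C@@H]([C@H](O[Si](C)(C)C(C)(C)C)c3ccc(OC)cc3)[C@@H]2c2cc(OC)cc3c2[C@@H](c2cc(OC)cc(OC)c2)[C@H](c2ccc(OC)cc2)O3)cc1
A5 | alternative 2 | 2-methyl-6,7-dihydrocyclopenta[b]pyran-4(5H)-one carrying ring A on C5, the dihydrobenzofuran on C6 and the silyloxy(4-methoxyphenyl)methyl group on C7, configured as in A4 | COc1ccc([C@H]2C3=C(OC(C)=CC3=O)[C@@H]([C@H](O[Si](C)(C)C(C)(C)C)c3ccc(OC)cc3)[C@@H]2c2cc(OC)cc3c2[C@@H](c2cc(OC)cc(OC)c2)[C@H](c2ccc(OC)cc2)O3)cc1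
A6 | alternative 3 | octamethyl ether of the target with Cα as ketone (identical with 26) | COc1ccc([C@H]2c3c(OC)cc(OC)cc3[C@@H](C(=O)c3ccc(OC)cc3)[C@@H]2c2cc(OC)cc3c2[C@@H](c2cc(OC)cc(OC)c2)[C@H](c2ccc(OC)cc2)O3)cc1
A7 | alternative 3 | indanyl ketone whose ring C is a phenol bearing the (3,5-dimethoxyphenyl)(4-methylbenzenesulfonyl)methyl group at C3a′ (sulfone carbon unassigned) | COc1ccc([C@H]2c3c(OC)cc(OC)cc3[C@@H](C(=O)c3ccc(OC)cc3)[C@@H]2c2cc(OC)cc(O)c2C(c2cc(OC)cc(OC)c2)S(=O)(=O)c2ccc(C)cc2)cc1
A8 | alternative 3 | (4-methoxyphenyl)methylide of tetrahydrothiophenium | COc1ccc([CH-][S+]2CCCC2)cc1
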